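## Retrosynthetic overview

1. Target 18 ⇐ diester 17 (reduction of both esters) ⇐ bromo ester 15 + methyl acrylate (Heck).
2. Dihydrobenzofuran ring of 15 ⇐ oxidative ring contraction of (2R)-flavanone 14: the aryl carbon C4a shifts from C4 to C3, and C4 becomes the exocyclic ester carbon (C9).
3. Pyranone ring of 14 ⇐ enantioselective 6-endo oxa-Michael closure of 2'-hydroxychalcone 13 (new, chiral Brønsted acid), run in one flask with the contraction.
4. 13 ⇐ aldol condensation of acetophenone 12 (catechol → guaiacol → bromide → ortho-acetylation) with aldehyde 6 (p-cresol → dibromo-hydroxybenzaldehyde → methoxylation/methylation).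
5. Ring order: both benzene rings are bought; the pyranone ring is made first and then contracted to the dihydrofuran ring.

Assumption: the sense of induction of the new catalyst in step 7 must be fixed by experiment; "IDPi" (a BINOL-derived imidodiphosphorimidate Brønsted acid with an N-triflyl core) means the enantiomer that gives the (2R)-flavanone 14.

## Route

Step 1
Reactants: 1 p-cresol (4-methylphenol)
Product: 4 3,5-dibromo-4-hydroxybenzaldehyde, via 2,6-dibromo-4-methylphenol 2 (not isolated), via 2,6-dibromo-4-(dibromomethyl)phenol 3 (not isolated)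
Conditions: Br2 (4.1 equiv), o-dichlorobenzene, 35 °C then 150–160 °C; then H2O/aq. HBr, 100 °C
Reagents that add atoms: bromine (BrBr), water (O)
Why: Electrophilic aromatic bromination fills both positions ortho to OH (para is blocked), hot Br2 then brominates the methyl group twice by a radical chain (benzylic bromination), and hydrolysis of the benzal bromide gives the aldehyde; no stereocentre.

Step 2
Reactants: 4 3,5-dibromo-4-hydroxybenzaldehyde
Product: 6 3,4,5-trimethoxybenzaldehyde, via sodium 4-formyl-2,6-dimethoxyphenolate 5 (not isolated)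
Conditions: NaOMe (4 equiv), CuCl (10 mol%), DMF/MeOH, 115 °C; then Me2SO4, 50 °C
Reagents that add atoms: sodium methoxide ([Na+].[O-]C), dimethyl sulfate (COS(=O)(=O)OC)
Why: Cu(I)-catalysed Ullmann-type methoxylation replaces both aryl bromides while the para-phenoxide shields the aldehyde from methoxide, and the phenoxide is then O-methylated in the same pot (Williamson ether synthesis).

Step 3
Reactants: 7 catechol (benzene-1,2-diol)
Product: 8 guaiacol (2-methoxyphenol)
Conditions: MeI (1.0 equiv), K2CO3 (1.0 equiv), acetone, reflux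
Reagents that add atoms: iodomethane (CI)
Why: Williamson mono-O-methylation of the catechol mono-anion with one equivalent of MeI; guaiacol is separated from veratrole and unreacted catechol by distillation.

Step 4
Reactants: 8 guaiacol
Product: 9 4-bromo-2-methoxyphenol
Conditions: NBS (1.0 equiv), MeCN, 0 °C
Reagents that add atoms: N-bromosuccinimide (O=C1CCC(=O)N1Br)
Why: Electrophilic aromatic bromination goes para to the free OH, the stronger director, and this also blocks the para position for the next step.

Step 5
Reactants: 9 4-bromo-2-methoxyphenol; 10 acetic anhydride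
Product: 12 1-(5-bromo-2-hydroxy-3-methoxyphenyl)ethan-1-one, via 4-bromo-2-methoxyphenyl acetate 11 (not isolated)
Conditions: Ac2O (1.2 equiv), Sc(OTf)3 (10 mol%), toluene/MeNO2, 100 °C
Reagents that add atoms: none
Why: O-acetylation followed by Lewis-acid Fries rearrangement (net ortho-C-acylation); the para position carries Br, the other ortho position carries OMe, and the chelated o-hydroxy ketone is the favoured product.

Step 6
Reactants: 12 1-(5-bromo-2-hydroxy-3-methoxyphenyl)ethan-1-one; 6 3,4,5-trimethoxybenzaldehyde
Product: 13 (E)-1-(5-bromo-2-hydroxy-3-methoxyphenyl)-3-(3,4,5-trimethoxyphenyl)prop-2-en-1-one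
Conditions: KOH (3 equiv), EtOH/H2O, rt; then aq. HCl
Reagents that add atoms: none
Why: Claisen–Schmidt aldol condensation of the methyl ketone enolate with the non-enolisable aldehyde; E1cB dehydration gives the conjugated (E)-enone.

Step 7
Reactants: 13 (E)-2'-hydroxychalcone
Product: 15 methyl (2R,3R)-5-bromo-7-methoxy-2-(3,4,5-trimethoxyphenyl)-2,3-dihydro-1-benzofuran-3-carboxylate (2,3-trans), via (2R)-flavanone 14 (not isolated)
Conditions: (i) IDPi (2.5 mol%), CHCl3, 25 °C; (ii) HC(OMe)3, PhI(OAc)2 (1.2 equiv), H2SO4 (cat.), 0 °C → rt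
Reagents that add atoms: trimethyl orthoformate (COC(OC)OC)
Why: Proposed new method: a confined, strongly acidic chiral imidodiphosphorimidate protonates the enone carbonyl of 13 (breaking the internal OH···O=C hydrogen bond) and the phenol closes 6-endo on the β-carbon inside the chiral ion pair, which sets C2 as R with no base present that could racemise the flavanone by retro-oxa-Michael opening; acid, orthoformate and PhI(OAc)2 then convert 14 into its enol ether, iodinate C3 anti to the 2-aryl group and trigger the 1,2-shift of the aryl carbon C4a from C4 to C3 with loss of PhI (oxidative ring contraction), which sets C3 trans to the aryl group (also the thermodynamic epimer) and leaves C2 untouched; the closest known reaction types are the chiral N-triflylphosphoramide-catalysed aza-Michael cyclisation of 2'-aminochalcones to 2-aryl-2,3-dihydroquinolin-4-ones and the PhI(OAc)2/HC(OMe)3/H2SO4 ring contraction of racemic flavanones to trans-2-aryl-2,3-dihydrobenzofuran-3-carboxylates.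

Step 8
Reactants: 15 bromo ester; 16 methyl acrylate
Product: 17 methyl (2R,3R)-7-methoxy-5-[(E)-3-methoxy-3-oxoprop-1-en-1-yl]-2-(3,4,5-trimethoxyphenyl)-2,3-dihydro-1-benzofuran-3-carboxylate
Conditions: Pd2(dba)3 (1.5 mol%), [HP(t-Bu)3]BF4 (6 mol%), Cy2NMe (1.2 equiv), dioxane, 70 °C
Reagents that add atoms: none
Why: Mizoroki–Heck reaction of the aryl bromide with the acrylate; syn β-hydride elimination gives the (E)-cinnamate, and the mild amine base at 70 °C does not enolise the C3 ester, so both stereocentres stay.

Step 9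
Reactants: 17 diester
Product: 18 (-)-(7R,8S,7'E)-3,4,5,5'-tetramethoxy-4',7-epoxy-8,3'-neolign-7'-ene-9,9'-diol
Conditions: DIBAL-H (6 equiv), CH2Cl2, −78 → −20 °C; Rochelle salt work-up
Reagents that add atoms: none
Why: DIBAL-H reduces both methyl esters by 1,2-hydride delivery (no conjugate reduction of the cinnamate) at low temperature, so the (E)-alkene and both stereocentres are kept; the descriptor at C8 changes from R to S only because the CIP priorities change.

## Compound list

1 | p-cresol (4-methylphenol) | Cc1ccc(O)cc1 | starting material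
2 | 2,6-dibromo-4-methylphenol | Cc1cc(Br)c(O)c(Br)c1 | intermediate
3 | 2,6-dibromo-4-(dibromomethyl)phenol | BrC(Br)c1cc(Br)c(O)c(Br)c1 | intermediate
4 | 3,5-dibromo-4-hydroxybenzaldehyde | O=Cc1cc(Br)c(O)c(Br)c1 | intermediate
5 | sodium 4-formyl-2,6-dimethoxyphenolate | [Na+].[O-]c1c(OC)cc(C=O)cc1OC | intermediate
6 | 3,4,5-trimethoxybenzaldehyde | COc1cc(C=O)cc(OC)c1OC | intermediate
7 | catechol (benzene-1,2-diol) | Oc1ccccc1O | starting material
8 | guaiacol (2-methoxyphenol) | COc1ccccc1O | intermediate
9 | 4-bromo-2-methoxyphenol | COc1cc(Br)ccc1O | intermediate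
10 | acetic anhydride | CC(=O)OC(C)=O | starting material
11 | 4-bromo-2-methoxyphenyl acetate | CC(=O)Oc1ccc(Br)cc1OC | intermediate
12 | 1-(5-bromo-2-hydroxy-3-methoxyphenyl)ethan-1-one | CC(=O)c1cc(Br)cc(OC)c1O | intermediate
13 | (E)-1-(5-bromo-2-hydroxy-3-methoxyphenyl)-3-(3,4,5-trimethoxyphenyl)prop-2-en-1-one | COc1cc(/C=C/C(=O)c2cc(Br)cc(OC)c2O)cc(OC)c1OC | intermediate
14 | (2R)-6-bromo-8-methoxy-2-(3,4,5-trimethoxyphenyl)-2,3-dihydro-4H-chromen-4-one | COc1cc([C@@H]2Oc3c(OC)cc(Br)cc3C(=O)C2)cc(OC)c1OC | intermediate
15 | methyl (2R,3R)-5-bromo-7-methoxy-2-(3,4,5-trimethoxyphenyl)-2,3-dihydro-1-benzofuran-3-carboxylate (trans) | COc1cc([C@@H]2Oc3c(OC)cc(Br)cc3[C@H]2C(=O)OC)cc(OC)c1OC | intermediate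
16 | methyl acrylate | C=CC(=O)OC | starting material
17 | methyl (2R,3R)-7-methoxy-5-[(E)-3-methoxy-3-oxoprop-1-en-1-yl]-2-(3,4,5-trimethoxyphenyl)-2,3-dihydro-1-benzofuran-3-carboxylate | COc1cc([C@@H]2Oc3c(OC)cc(/C=C/C(=O)OC)cc3[C@H]2C(=O)OC)cc(OC)c1OC | intermediate
18 | (-)-(7R,8S,7'E)-3,4,5,5'-tetramethoxy-4',7-epoxy-8,3'-neolign-7'-ene-9,9'-diol | COc1cc([C@@H]2Oc3c(OC)cc(/C=C/CO)cc3[C@H]2CO)cc(OC)c1OC | target

## Step count and risks

Total steps: 9. Longest linear sequence: 7 (steps 3, 4, 5, 6, 7, 8, 9 from catechol); the aldehyde branch (steps 1, 2) joins at step 6.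

The three steps most likely to fail:

Step 7 (the proposed new step). The chiral acid may give low ee or slow closure, and the one-flask oxidation may give the isoflavone by 2,3-aryl shift. The fallback uses known chemistry, sets out from 13 and comes back at 15. Chalcone 13 is cyclised with NaOAc in refluxing EtOH to racemic 6-bromo-8-methoxy-2-(3,4,5-trimethoxyphenyl)chroman-4-one F1. F1 is then resolved kinetically by asymmetric transfer hydrogenation (Cp*RhCl(TsDPEN), HCO2H/Et3N, EtOAc, rt, stopped near 50–55 % conversion), using the catalyst antipode that reduces the 2S ketone. This turns the unwanted enantiomer into the cis alcohol (2S,4S)-6-bromo-8-methoxy-2-(3,4,5-trimethoxyphenyl)chroman-4-ol F2, which is removed by chromatography, and leaves the (2R)-flavanone 14. Here 14 is isolated and recrystallised, then ring-contracted in a separate operation with PhI(OAc)2, HC(OMe)3 and H2SO4 to give 15.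

Step 5. The Fries step may acylate para to the methoxy group (C5) or cleave the methyl ether. The fallback sets out from 9 and comes back at 12. Magnesium-mediated ortho-formylation (MgCl2, Et3N, paraformaldehyde, MeCN, reflux) gives 5-bromo-2-hydroxy-3-methoxybenzaldehyde F3 with ortho delivery through the magnesium phenoxide. Addition of MeMgBr (2.5 equiv, THF, 0 °C) gives racemic 4-bromo-2-(1-hydroxyethyl)-6-methoxyphenol F4. Benzylic oxidation with MnO2 in CH2Cl2 then gives 12.

Step 8. The amine base at 70 °C could enolise the β-aryloxy ester and open the ring by E1cB, which would erode the C7 configuration, or the electron-rich bromide could react sluggishly. The fallback sets out from 15 and comes back at 18. The ester is reduced first (DIBAL-H, CH2Cl2, −78 °C) to [(2R,3S)-5-bromo-7-methoxy-2-(3,4,5-trimethoxyphenyl)-2,3-dihydro-1-benzofuran-3-yl]methanol F5, which no longer has an acidic C–H. A base-free Stille coupling (Pd(PPh3)4, toluene, 100 °C) with (E)-3-(tributylstannyl)prop-2-en-1-ol F6, made from propargyl alcohol and Bu3SnH (AIBN, 80 °C), then gives 18 directly.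

## Further compounds

F1 | step 7 | rac-6-bromo-8-methoxy-2-(3,4,5-trimethoxyphenyl)chroman-4-one | COc1cc(C2Oc3c(OC)cc(Br)cc3C(=O)C2)cc(OC)c1OC
F2 | step 7 | (2S,4S)-6-bromo-8-methoxy-2-(3,4,5-trimethoxyphenyl)chroman-4-ol | COc1cc([C@H]2Oc3c(OC)cc(Br)cc3[C@@H](O)C2)cc(OC)c1OC
F3 | step 5 | 5-bromo-2-hydroxy-3-methoxybenzaldehyde | O=Cc1cc(Br)cc(OC)c1O
F4 | step 5 | rac-4-bromo-2-(1-hydroxyethyl)-6-methoxyphenol | CC(O)c1cc(Br)cc(OC)c1O
F5 | step 8 | [(2R,3S)-5-bromo-7-methoxy-2-(3,4,5-trimethoxyphenyl)-2,3-dihydro-1-benzofuran-3-yl]methanol | COc1cc([C@@H]2Oc3c(OC)cc(Br)cc3[C@H]2CO)cc(OC)c1OC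
F6 | step 8 | (E)-3-(tributylstannyl)prop-2-en-1-ol | CCCC[Sn](CCCC)(CCCC)/C=C/CO
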